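**Retrosynthetic overview**

- Feature: in ring A the ester carbon C1 lies between two oxygen-bearing carbons, C2 (O-prenyl) and C6 (O-aryl to ring B), with the methyl group para at C4. A benzyne across C1–C6 that already carries the C2 oxygen can therefore take up the ring B oxygen at C6 and a carboxyl carbon at C1 in one operation.
- Last disconnections: the ring A C2 O–prenyl bond (Williamson), then the C6–O(aryl) and C1–CO2Me bonds together (aryne + ring B phenoxide + CO2, then MeI).
- Aryne precursor 17 comes from orcinol (mono-methoxymethylation, carbamate-directed ortho-silylation, triflation).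
- Ring B phenol 8 comes from 2-hydroxy-5-methoxybenzaldehyde (bromination, hydroxylation, dianion prenylation, reduction, silylation).
- No ring is built: both benzene rings are bought; ring B is elaborated in the longest line and ring A is joined to it in the key step.

Key step: step 10

Remark: the benzylic oxygen of ring B is carried as a tert-butyldimethylsilyl ether. It can be placed selectively on the salicyl alcohol, and it is cleaved by the same mild acid as the ring A methoxymethyl ether, so the aryl prenyl ether is not exposed to the stronger acid that an alkyl acetal would need.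

**Route**

Step 1
Reactants: 1 2-hydroxy-5-methoxybenzaldehyde
Product: 2 3-bromo-2-hydroxy-5-methoxybenzaldehyde
Conditions: Br2, NaOAc, AcOH, rt
Reagents that add atoms: bromine, BrBr
Why: Electrophilic aromatic bromination directed by the phenol, whose para position is blocked by the methoxy group, so that C3 is the only free position ortho to the hydroxyl, with NaOAc buffering the HBr.

Step 2
Reactants: 2 3-bromo-2-hydroxy-5-methoxybenzaldehyde
Product: 3 2,3-dihydroxy-5-methoxybenzaldehyde
Conditions: Cu powder, aq. NaOH, reflux, argon; then aq. HCl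
Reagents that add atoms: sodium hydroxide, [Na+].[OH-]
Why: Copper-mediated Ullmann-type hydroxylation of an ortho-bromophenol in hot alkali, the reaction type that turns 5-bromovanillin into 5-hydroxyvanillin, run under argon because the catechol is oxidisable.

Step 3
Reactants: 3 2,3-dihydroxy-5-methoxybenzaldehyde; 4 prenyl bromide (1-bromo-3-methylbut-2-ene)
Product: 6 2-hydroxy-5-methoxy-3-(3-methylbut-2-enyloxy)benzaldehyde, via disodium catecholate 5 (not isolated)
Conditions: NaH (2.2 equiv), DMSO, rt; then 4 (1.0 equiv), rt
Reagents that add atoms: prenyl bromide 4, CC(C)=CCBr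
Why: Regioselective Williamson mono-alkylation of a catecholate dianion, in which the C2 phenoxide is delocalised into the ortho formyl group and the C3 phenoxide is therefore the more nucleophilic oxygen for the single equivalent of bromide.

Step 4
Reactants: 6 2-hydroxy-5-methoxy-3-(3-methylbut-2-enyloxy)benzaldehyde
Product: 7 2-(hydroxymethyl)-4-methoxy-6-(3-methylbut-2-enyloxy)phenol
Conditions: NaBH4, MeOH, 0 °C
Reagents that add atoms: none
Why: Hydride reduction of the aldehyde to the primary benzylic alcohol, which leaves the prenyl alkene and the aryl ethers untouched.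

Step 5
Reactants: 7 2-(hydroxymethyl)-4-methoxy-6-(3-methylbut-2-enyloxy)phenol
Product: 8 2-[(tert-butyldimethylsilyloxy)methyl]-4-methoxy-6-(3-methylbut-2-enyloxy)phenol
Conditions: TBSCl (1.05 equiv), imidazole, CH2Cl2, 0 °C
Reagents that add atoms: tert-butyldimethylsilyl chloride, CC(C)(C)[Si](C)(C)Cl
Why: Chemoselective silylation of the primary benzylic alcohol of a salicyl alcohol, the phenol being shielded by its two ortho substituents and an internal hydrogen bond.

Step 6
Reactants: 9 orcinol (5-methylbenzene-1,3-diol)
Product: 10 3-(methoxymethoxy)-5-methylphenol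
Conditions: MOMCl (1.0 equiv), K2CO3, acetone, 0 °C to rt
Reagents that add atoms: chloromethyl methyl ether, COCCl
Why: Williamson-type O-alkylation of one of the two equivalent phenols, which should give the single possible mono-ether in a statistical mixture with bis-ether and unchanged orcinol, from which it is separated by chromatography.

Step 7
Reactants: 10 3-(methoxymethoxy)-5-methylphenol
Product: 11 3-(methoxymethoxy)-5-methylphenyl N-isopropylcarbamate
Conditions: i-PrNCO, Et3N (cat.), CH2Cl2, rt
Reagents that add atoms: isopropyl isocyanate, CC(C)N=C=O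
Why: Base-catalysed addition of the phenol to the isocyanate (carbamoylation) installs the directing group for the ortho-metalation.

Step 8
Reactants: 11 3-(methoxymethoxy)-5-methylphenyl N-isopropylcarbamate
Product: 15 3-(methoxymethoxy)-5-methyl-2-(trimethylsilyl)phenyl N-isopropylcarbamate, via N-TBS carbamate 12 (not isolated), via aryllithium 13 (not isolated), via N-TBS C-TMS carbamate 14 (not isolated)
Conditions: TBSOTf, TMEDA, Et2O, 0 °C to rt; then n-BuLi, TMEDA, −78 °C; then TMSCl, −78 °C to rt; aq. NaHSO4
Reagents that add atoms: chlorotrimethylsilane, C[Si](C)(C)Cl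
Why: Directed ortho-metalation in which, after in situ N-silylation of the carbamate N–H, n-BuLi/TMEDA removes the ring proton between the carbamate and the methoxymethoxy group (the only site activated by both), TMSCl quenches the aryllithium and the N–Si bond is hydrolysed at work-up.

Step 9
Reactants: 15 3-(methoxymethoxy)-5-methyl-2-(trimethylsilyl)phenyl N-isopropylcarbamate
Product: 17 3-(methoxymethoxy)-5-methyl-2-(trimethylsilyl)phenyl trifluoromethanesulfonate, via DBU-H phenoxide 16 (not isolated)
Conditions: DBU, Et2NH, MeCN, 40 °C; then PhNTf2, rt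
Reagents that add atoms: N-phenylbis(trifluoromethanesulfonimide), O=S(=O)(N(c1ccccc1)S(=O)(=O)C(F)(F)F)C(F)(F)F
Why: E1cB cleavage of the N-monoalkyl aryl carbamate releases the phenoxide and isopropyl isocyanate, which diethylamine scavenges as a urea, and the phenoxide is O-triflated in the same flask.

Step 10
Reactants: 8 2-[(tert-butyldimethylsilyloxy)methyl]-4-methoxy-6-(3-methylbut-2-enyloxy)phenol; 17 3-(methoxymethoxy)-5-methyl-2-(trimethylsilyl)phenyl trifluoromethanesulfonate
Product: 22 methyl 2-(methoxymethoxy)-4-methyl-6-[2-[(tert-butyldimethylsilyloxy)methyl]-4-methoxy-6-(3-methylbut-2-enyloxy)phenoxy]benzoate, via potassium phenoxide 18 (not isolated), via aryne 19 (not isolated), via aryl anion 20 (not isolated), via potassium carboxylate 21 (not isolated)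
Conditions: KH (1.0 equiv), THF, 0 °C; then KF, 18-crown-6, CO2 (1 atm), slow addition of 17, 0 °C to rt; then MeI, DMF, rt
Reagents that add atoms: carbon dioxide, O=C=O; methyl iodide, CI
Why: Proposed new method: fluoride from KF/18-crown-6 attacks the trimethylsilyl group of 17 and triflate leaves to give aryne 19, whose triple bond is polarised by the inductively withdrawing methoxymethoxy group on the neighbouring carbon, so that the pre-formed potassium phenoxide 18 attacks the remote aryne carbon (the future C6) and the negative charge develops on the future C1, between the two oxygen-bearing carbons. In THF with no O–H or acidic C–H donor present, aryl anion 20 should be captured by dissolved CO2 to give carboxylate 21, which methyl iodide esterifies at oxygen in the same flask. The closest known reaction types are the three-component couplings of arynes with amines or other neutral nucleophiles and CO2, and the regioselective addition of phenols to 3-alkoxybenzynes that ends in protonation; the new element is carboxylation of the anion that follows an oxygen nucleophile. No ring is closed and no stereocentre is formed. The step needs regioselectivity on the aryne, secured by the C2 oxygen substituent and reinforced by the bulk of the 2,6-disubstituted phenoxide; O- rather than C-arylation, secured because both ortho positions and the para position of the ring B phenoxide are substituted; and carboxylation rather than protonation, secured by making the phenoxide with KH and masking the benzylic alcohol as a silyl ether. The trimethylsilyl group next to the triflate is attacked by fluoride much faster than the hindered tert-butyldimethylsilyl ether, and the ring A oxygen is carried as a methoxymethyl ether so that no allylic C–H sits beside the aryne for an intramolecular ene reaction.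

Step 11
Reactants: 22 methyl 2-(methoxymethoxy)-4-methyl-6-[2-[(tert-butyldimethylsilyloxy)methyl]-4-methoxy-6-(3-methylbut-2-enyloxy)phenoxy]benzoate
Product: 23 methyl 2-hydroxy-6-[2-(hydroxymethyl)-4-methoxy-6-(3-methylbut-2-enyloxy)phenoxy]-4-methylbenzoate
Conditions: HCl (ca. 0.5 M) in MeOH, 0 °C to rt
Reagents that add atoms: none
Why: Acid-catalysed methanolysis (acetal exchange) of the aryl methoxymethyl ether ortho to the ester, together with acid-catalysed desilylation of the primary silyl ether, both of which proceed under dilute acid at or below room temperature where the aryl prenyl ether and the methyl ester should persist.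

Step 12
Reactants: 23 methyl 2-hydroxy-6-[2-(hydroxymethyl)-4-methoxy-6-(3-methylbut-2-enyloxy)phenoxy]-4-methylbenzoate; 4 prenyl bromide (1-bromo-3-methylbut-2-ene)
Product: 24 methyl 2-[2-(hydroxymethyl)-4-methoxy-6-(3-methylbut-2-enyloxy)phenoxy]-4-methyl-6-(3-methylbut-2-enyloxy)benzoate (target)
Conditions: 4 (1.2 equiv), K2CO3, DMF, 40 °C
Reagents that add atoms: prenyl bromide 4, CC(C)=CCBr
Why: Williamson etherification in which K2CO3 deprotonates only the salicylate phenol, so that the benzylic alcohol stays free and O-alkylation occurs at ring A C2–O.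

**Compound list**

1 | 2-hydroxy-5-methoxybenzaldehyde | COc1ccc(O)c(C=O)c1 | starting material
2 | 3-bromo-2-hydroxy-5-methoxybenzaldehyde | COc1cc(Br)c(O)c(C=O)c1 | intermediate
3 | 2,3-dihydroxy-5-methoxybenzaldehyde | COc1cc(O)c(O)c(C=O)c1 | intermediate
4 | prenyl bromide (1-bromo-3-methylbut-2-ene) | CC(C)=CCBr | starting material
5 | disodium 3-formyl-5-methoxybenzene-1,2-diolate (not isolated) | COc1cc([O-])c([O-])c(C=O)c1.[Na+].[Na+] | intermediate
6 | 2-hydroxy-5-methoxy-3-(3-methylbut-2-enyloxy)benzaldehyde | COc1cc(OCC=C(C)C)c(O)c(C=O)c1 | intermediate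
7 | 2-(hydroxymethyl)-4-methoxy-6-(3-methylbut-2-enyloxy)phenol | COc1cc(CO)c(O)c(OCC=C(C)C)c1 | intermediate
8 | 2-[(tert-butyldimethylsilyloxy)methyl]-4-methoxy-6-(3-methylbut-2-enyloxy)phenol | COc1cc(CO[Si](C)(C)C(C)(C)C)c(O)c(OCC=C(C)C)c1 | intermediate
9 | orcinol (5-methylbenzene-1,3-diol) | Cc1cc(O)cc(O)c1 | starting material
10 | 3-(methoxymethoxy)-5-methylphenol | COCOc1cc(C)cc(O)c1 | intermediate
11 | 3-(methoxymethoxy)-5-methylphenyl N-isopropylcarbamate | COCOc1cc(C)cc(OC(=O)NC(C)C)c1 | intermediate
12 | 3-(methoxymethoxy)-5-methylphenyl N-(tert-butyldimethylsilyl)-N-isopropylcarbamate (not isolated) | COCOc1cc(C)cc(OC(=O)N(C(C)C)[Si](C)(C)C(C)(C)C)c1 | intermediate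
13 | 2-lithio derivative of 12, lithium between the carbamate and the methoxymethoxy group (not isolated) | COCOc1cc(C)cc(OC(=O)N(C(C)C)[Si](C)(C)C(C)(C)C)c1[Li] | intermediate
14 | 3-(methoxymethoxy)-5-methyl-2-(trimethylsilyl)phenyl N-(tert-butyldimethylsilyl)-N-isopropylcarbamate (not isolated) | COCOc1cc(C)cc(OC(=O)N(C(C)C)[Si](C)(C)C(C)(C)C)c1[Si](C)(C)C | intermediate
15 | 3-(methoxymethoxy)-5-methyl-2-(trimethylsilyl)phenyl N-isopropylcarbamate | COCOc1cc(C)cc(OC(=O)NC(C)C)c1[Si](C)(C)C | intermediate
16 | 1,8-diazabicyclo[5.4.0]undec-7-enium 3-(methoxymethoxy)-5-methyl-2-(trimethylsilyl)phenoxide (not isolated) | COCOc1cc(C)cc([O-])c1[Si](C)(C)C.C1CCC2=[NH+]CCCN2CC1 | intermediate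
17 | 3-(methoxymethoxy)-5-methyl-2-(trimethylsilyl)phenyl trifluoromethanesulfonate | COCOc1cc(C)cc(OS(=O)(=O)C(F)(F)F)c1[Si](C)(C)C | intermediate
18 | potassium 2-[(tert-butyldimethylsilyloxy)methyl]-4-methoxy-6-(3-methylbut-2-enyloxy)phenoxide (not isolated) | COc1cc(CO[Si](C)(C)C(C)(C)C)c([O-])c(OCC=C(C)C)c1.[K+] | intermediate
19 | 3-(methoxymethoxy)-5-methylbenzyne (not isolated) | COCOC1=CC(C)=CC#C1 | intermediate
20 | potassium aryl anion: ring A C1 carbanion between C2–OMOM and C6–O–ring B (not isolated) | COCOc1cc(C)cc(Oc2c(CO[Si](C)(C)C(C)(C)C)cc(OC)cc2OCC=C(C)C)[c-]1.[K+] | intermediate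
21 | potassium 2-(methoxymethoxy)-4-methyl-6-[2-[(tert-butyldimethylsilyloxy)methyl]-4-methoxy-6-(3-methylbut-2-enyloxy)phenoxy]benzoate (not isolated) | COCOc1cc(C)cc(Oc2c(CO[Si](C)(C)C(C)(C)C)cc(OC)cc2OCC=C(C)C)c1C(=O)[O-].[K+] | intermediate
22 | methyl 2-(methoxymethoxy)-4-methyl-6-[2-[(tert-butyldimethylsilyloxy)methyl]-4-methoxy-6-(3-methylbut-2-enyloxy)phenoxy]benzoate | COC(=O)c1c(OCOC)cc(C)cc1Oc1c(CO[Si](C)(C)C(C)(C)C)cc(OC)cc1OCC=C(C)C | intermediate
23 | methyl 2-hydroxy-6-[2-(hydroxymethyl)-4-methoxy-6-(3-methylbut-2-enyloxy)phenoxy]-4-methylbenzoate | COC(=O)c1c(O)cc(C)cc1Oc1c(CO)cc(OC)cc1OCC=C(C)C | intermediate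
24 | methyl 2-[2-(hydroxymethyl)-4-methoxy-6-(3-methylbut-2-enyloxy)phenoxy]-4-methyl-6-(3-methylbut-2-enyloxy)benzoate | COC(=O)c1c(OCC=C(C)C)cc(C)cc1Oc1c(CO)cc(OC)cc1OCC=C(C)C | target

**Step count and risks**

Total step count: 12. Longest linear sequence: 8 steps (steps 1–5, then 10–12).

Steps most likely to fail:

1. Step 10 (proposed new method). The aryl anion may be protonated before it meets CO2, the phenoxide may be held back as its carbonate while the aryne oligomerises, or fluoride may start to cleave the benzylic silyl ether. The fallback uses known chemistry and sets out from phenol 8 and silyl triflate 17. Aryne O-arylation of the free phenol (CsF, MeCN, rt) should give the protonated diaryl ether tert-butyl{[5-methoxy-2-[3-(methoxymethoxy)-5-methylphenoxy]-3-(3-methylbut-2-enyloxy)phenyl]methoxy}dimethylsilane F1. Directed ortho-metalation of F1 (n-BuLi, Et2O, 0 °C) at the ring A carbon between the methoxymethoxy and aryloxy groups, the methoxymethoxy group being the strongest director in the molecule, followed by a methyl chloroformate quench at −78 °C, comes back to the route at 22.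

2. Step 11. The ring B prenyl ether may ionise or shift to carbon under the acid while the methoxymethyl ether is being cleaved. The fallback sets out from 22 and removes all three acid-labile groups on purpose. TsOH·H2O in MeOH at 50 °C, with methanol as solvent trapping the prenyl cation, should give methyl 2-hydroxy-6-[2-hydroxy-6-(hydroxymethyl)-4-methoxyphenoxy]-4-methylbenzoate F2. Both phenols of F2 are then alkylated with prenyl bromide 4 (2.2 equiv) and K2CO3 in DMF, the benzylic alcohol staying free, which comes back to the route at target 24.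

3. Step 2. Hydroxylation may stall, hydrodebromination may compete, or the catechol aldehyde may be oxidised in hot alkali. The fallback sets out from 2 and avoids both the copper step and the free catechol. NaBH4 reduction should give 2-bromo-6-(hydroxymethyl)-4-methoxyphenol F3. Acetonide formation (2,2-dimethoxypropane, TsOH cat., acetone) should give 8-bromo-6-methoxy-2,2-dimethyl-4H-1,3-benzodioxine F4. Bromine–lithium exchange (n-BuLi, THF, −78 °C), B(OMe)3 and oxidation with H2O2/NaOH should give 6-methoxy-2,2-dimethyl-4H-1,3-benzodioxin-8-ol F5. Prenyl bromide 4 with K2CO3 should give 6-methoxy-2,2-dimethyl-8-(3-methylbut-2-enyloxy)-4H-1,3-benzodioxine F6. Hydrolysis of the acetonide (AcOH, H2O, THF, 40 °C) comes back to the route at 7.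

**Further compounds**

F1 | step 10 | tert-butyl{[5-methoxy-2-[3-(methoxymethoxy)-5-methylphenoxy]-3-(3-methylbut-2-enyloxy)phenyl]methoxy}dimethylsilane | COCOc1cc(C)cc(Oc2c(CO[Si](C)(C)C(C)(C)C)cc(OC)cc2OCC=C(C)C)c1
F2 | step 11 | methyl 2-hydroxy-6-[2-hydroxy-6-(hydroxymethyl)-4-methoxyphenoxy]-4-methylbenzoate | COC(=O)c1c(O)cc(C)cc1Oc1c(CO)cc(OC)cc1O
F3 | step 2 | 2-bromo-6-(hydroxymethyl)-4-methoxyphenol | COc1cc(Br)c(O)c(CO)c1
F4 | step 2 | 8-bromo-6-methoxy-2,2-dimethyl-4H-1,3-benzodioxine | COc1cc(Br)c2OC(C)(C)OCc2c1
F5 | step 2 | 6-methoxy-2,2-dimethyl-4H-1,3-benzodioxin-8-ol | COc1cc(O)c2OC(C)(C)OCc2c1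
F6 | step 2 | 6-methoxy-2,2-dimethyl-8-(3-methylbut-2-enyloxy)-4H-1,3-benzodioxine | COc1cc(OCC=C(C)C)c2OC(C)(C)OCc2c1
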